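**Retrosynthetic overview**

1. Last operation: the four MOM ethers are removed from a (2S)-flavanone–flavone biaryl.
2. Key disconnection: C3–C4 of the flavanone (ring C). A rhodium-catalysed enantioselective intramolecular hydroacylation turns an achiral 2-(1-arylethenyloxy)-6-hydroxybenzaldehyde into the chromanone and sets C2 in the same operation.
3. Enabling feature: on ring A the formyl carbon (future C4) sits between a free phenol (future C5–OH, which anchors rhodium as a phenoxide) and the ether oxygen O1 that carries the 1,1-disubstituted C2=C3 enol ether alkene. The terminal CH2 (C3) therefore lies one six-membered ring away from the acyl carbon.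
4. The enol ether aldehyde comes from a Suzuki–Miyaura union (C3'–C8'' biaryl bond) of 8-iodo-bis-MOM-acacetin with a ring B boronate. The enol ether itself comes from Mitsunobu etherification of 2,6-dihydroxy-4-MOM-benzaldehyde with a bromohydrin, followed by E2 loss of HBr.
5. Ring order: both flavone rings are bought intact as acacetin, then the biaryl bond is made, and the flavanone ring C is closed last.

Key step: step 10

Assumption: the C3'–C8'' biaryl axis is taken as freely rotating (no axial descriptor is given), so C2 of the flavanone is the only stereo-element to control.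

**Route**

Step 1
Reactants: 1 acacetin (5,7-dihydroxy-2-(4-methoxyphenyl)-4H-chromen-4-one)
Product: 2 5,7-bis(methoxymethoxy)-2-(4-methoxyphenyl)-4H-chromen-4-one
Conditions: NaH (2.5 equiv), MOMCl (2.5 equiv), DMF, 0 °C to rt
Reagents that add atoms: chloromethyl methyl ether (MOMCl), COCCl
Why: Williamson-type O-alkylation of both phenoxides; NaH is used because the 5-OH is hydrogen-bonded to the C4 carbonyl and is not ionized by amine bases, and the aryl methyl ether of the anisyl ring is untouched.

Step 2
Reactants: 2 5,7-bis(methoxymethoxy)-2-(4-methoxyphenyl)-4H-chromen-4-one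
Product: 3 8-iodo-5,7-bis(methoxymethoxy)-2-(4-methoxyphenyl)-4H-chromen-4-one
Conditions: NIS (1.1 equiv), DMF, rt to 40 °C, dark
Reagents that add atoms: N-iodosuccinimide (NIS), O=C1CCC(=O)N1I
Why: Electrophilic aromatic iodination of the phloroglucinol-type ring A under acid-free conditions that keep the MOM acetals; with the 5-oxygen alkylated, attack is expected at C8 (between the ring oxygen and 7-OMOM) rather than at C6, which is squeezed between two MOM ethers, and the site is to be confirmed by HMBC before going on.

Step 3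
Reactants: 4 2,4,6-trihydroxybenzaldehyde
Product: 5 2,6-dihydroxy-4-(methoxymethoxy)benzaldehyde
Conditions: MOMCl (1.0 equiv), i-Pr2NEt (1.1 equiv), THF, 0 °C
Reagents that add atoms: chloromethyl methyl ether (MOMCl), COCCl
Why: Selective Williamson-type alkylation, because the 4-OH is the most acidic hydroxyl and the only one not tied up in a hydrogen bond to the formyl group, so one equivalent of MOMCl should go there and leave the two ortho phenols free.

Step 4
Reactants: 6 1-(3-bromo-4-hydroxyphenyl)ethanone
Product: 7 1-[3-bromo-4-(methoxymethoxy)phenyl]ethanone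
Conditions: MOMCl (1.3 equiv), i-Pr2NEt (1.5 equiv), CH2Cl2, 0 °C to rt
Reagents that add atoms: chloromethyl methyl ether (MOMCl), COCCl
Why: Standard MOM protection (Williamson-type alkylation) of an acidic, unhindered phenol.

Step 5
Reactants: 7 1-[3-bromo-4-(methoxymethoxy)phenyl]ethanone
Product: 9 2-bromo-1-[3-bromo-4-(methoxymethoxy)phenyl]ethanone, via trimethylsilyl enol ether 8 (not isolated)
Conditions: LiN(SiMe3)2, Me3SiCl, THF, −78 °C; then NBS, THF, −78 to 0 °C
Reagents that add atoms: chlorotrimethylsilane, C[Si](C)(C)Cl (its atoms stay only in 8); N-bromosuccinimide (NBS), O=C1CCC(=O)N1Br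
Why: Kinetic enolization and O-silylation followed by electrophilic bromination of the silyl enol ether with NBS gives the phenacyl bromide under non-acidic conditions, which spares the MOM ether and avoids ring bromination.

Step 6
Reactants: 9 2-bromo-1-[3-bromo-4-(methoxymethoxy)phenyl]ethanone
Product: 10 rac-2-bromo-1-[3-bromo-4-(methoxymethoxy)phenyl]ethanol
Conditions: NaBH4, MeOH, −10 to 0 °C; aq NH4Cl quench
Reagents that add atoms: none
Why: Borohydride 1,2-reduction of the ketone at low temperature gives the bromohydrin without epoxide closure; the racemate is sufficient because this carbon becomes sp2 in step 8.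

Step 7
Reactants: 5 2,6-dihydroxy-4-(methoxymethoxy)benzaldehyde; 10 rac-2-bromo-1-[3-bromo-4-(methoxymethoxy)phenyl]ethanol
Product: 11 rac-2-{2-bromo-1-[3-bromo-4-(methoxymethoxy)phenyl]ethoxy}-6-hydroxy-4-(methoxymethoxy)benzaldehyde
Conditions: PPh3, DIAD, THF, 0 °C to rt (5 in slight excess)
Reagents that add atoms: none
Why: Mitsunobu etherification of the secondary benzylic alcohol with the acidic, formyl-activated phenol; after the first O-alkylation the remaining ortho hydroxyl is locked in a hydrogen bond to the aldehyde, so mono-etherification is expected, and the configuration of the new ether carbon is irrelevant.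

Step 8
Reactants: 11 rac-2-{2-bromo-1-[3-bromo-4-(methoxymethoxy)phenyl]ethoxy}-6-hydroxy-4-(methoxymethoxy)benzaldehyde
Product: 12 2-({1-[3-bromo-4-(methoxymethoxy)phenyl]ethenyl}oxy)-6-hydroxy-4-(methoxymethoxy)benzaldehyde
Conditions: KOtBu (2.2 equiv), THF, −20 to 0 °C; aq NH4Cl quench
Reagents that add atoms: none
Why: E2 dehydrobromination in which, once the phenol is masked as its phenoxide, tert-butoxide removes the benzylic oxygen-bearing hydrogen antiperiplanar to bromide and gives the 1-aryloxystyrene (the classical β-halo ether to vinyl ether elimination); the aldehyde has no α-hydrogen and tolerates the base.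

Step 9
Reactants: 12 2-({1-[3-bromo-4-(methoxymethoxy)phenyl]ethenyl}oxy)-6-hydroxy-4-(methoxymethoxy)benzaldehyde; 3 8-iodo-5,7-bis(methoxymethoxy)-2-(4-methoxyphenyl)-4H-chromen-4-one
Product: 14 2-hydroxy-4-(methoxymethoxy)-6-[(1-{3-[5,7-bis(methoxymethoxy)-2-(4-methoxyphenyl)-4-oxo-4H-chromen-8-yl]-4-(methoxymethoxy)phenyl}ethenyl)oxy]benzaldehyde, via aryl pinacol boronate 13 (not isolated)
Conditions: PdCl2(dppf) (5 mol %), B2pin2, KOAc, 1,4-dioxane, 85 °C; then 3, Pd(OAc)2/SPhos (5 mol %), aq K3PO4, 70 °C
Reagents that add atoms: bis(pinacolato)diboron, CC1(C)OB(OC1(C)C)B1OC(C)(C)C(C)(C)O1 (its atoms stay only in 13)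
Why: Miyaura borylation of the aryl bromide followed in the same flask by Suzuki–Miyaura coupling with the C8 iodide builds the tri-ortho-substituted C3'–C8'' biaryl bond; boron is placed on the less hindered ring B and the halide on the di-ortho-substituted flavone carbon, and the enol ether, the aldehyde and the phenoxide are inert to the weakly basic medium.

Step 10
Reactants: 14 2-hydroxy-4-(methoxymethoxy)-6-[(1-{3-[5,7-bis(methoxymethoxy)-2-(4-methoxyphenyl)-4-oxo-4H-chromen-8-yl]-4-(methoxymethoxy)phenyl}ethenyl)oxy]benzaldehyde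
Product: 15 8-{5-[(2S)-5-hydroxy-7-(methoxymethoxy)-4-oxo-3,4-dihydro-2H-chromen-2-yl]-2-(methoxymethoxy)phenyl}-5,7-bis(methoxymethoxy)-2-(4-methoxyphenyl)-4H-chromen-4-one
Conditions: [Rh(cod)(OMe)]2 (2.5 mol %), DTBM-SEGPHOS (5.5 mol %, the enantiomer that furnishes 2S), toluene (degassed), 4 Å MS, 70 °C
Reagents that add atoms: none
Why: Proposed new method: the rhodium methoxide exchanges with the free ortho-phenol to give a monovalent rhodium aryloxide, oxidative addition of the neighbouring formyl C–H gives a trivalent acyl rhodium hydride held in a five-membered O,C-chelate, the tethered 1,1-disubstituted enol ether alkene inserts into Rh–H with hydride going to the aryl- and oxygen-bearing carbon (future C2) and rhodium to the terminal CH2 (future C3), and C–C reductive elimination from the seven-membered rhodacycle forms the C3–C4 bond, the catalyst being freed by proton exchange with the next substrate phenol. The closest known reaction types are the rhodium/bisphosphine-catalysed enantioselective endo-hydroacylation of ortho-allylbenzaldehydes and of N-(1-substituted vinyl)indole-2-carbaldehydes bearing 1,1-disubstituted alkenes, together with the phenoxide-chelation-assisted hydroacylation of alkenes by salicylaldehydes; what is new is the use of an aryl 1-arylvinyl ether as the alkene to give a flavanone. Ring C (the dihydropyranone ring) is closed in a formal 6-endo-trig mode at the terminal alkene carbon. The C2 stereocenter is created in the hydride migratory insertion, whose alkene face is selected by the C2-symmetric bisphosphine (a model run is to show which ligand enantiomer delivers 15). The step needs regioselectivity for acyl transfer to CH2 over the 5-exo path to a 2-aryl-2-methylbenzofuran-3-one, which the aryl group on the internal alkene carbon secures because it disfavours a tertiary Rh–C bond and a quaternary-centre-forming reductive elimination, and it needs the acyl hydride to outlive decarbonylation, which the phenoxide chelate secures. The medium, free of added base and acid, also keeps the enol ether from hydrolysis or aldol-type closure to a flavylium ion and leaves the new flavanone configurationally stable.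

Step 11
Reactants: 15 8-{5-[(2S)-5-hydroxy-7-(methoxymethoxy)-4-oxo-3,4-dihydro-2H-chromen-2-yl]-2-(methoxymethoxy)phenyl}-5,7-bis(methoxymethoxy)-2-(4-methoxyphenyl)-4H-chromen-4-one
Product: 16 2,3-dihydropodocarpusflavone A (8-{5-[(2S)-5,7-dihydroxy-4-oxo-3,4-dihydro-2H-chromen-2-yl]-2-hydroxyphenyl}-5,7-dihydroxy-2-(4-methoxyphenyl)-4H-chromen-4-one)
Conditions: HCl (3 M aq), MeOH/THF, 40–45 °C
Reagents that add atoms: none
Why: Acid-catalysed acetal exchange removes all four MOM groups as dimethoxymethane while the aryl methyl ether is stable; the C2 stereocenter is not at risk because flavanone racemization runs through base-induced ring opening to the chalcone, which these conditions avoid.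

**Compound list**

1 | acacetin (5,7-dihydroxy-2-(4-methoxyphenyl)-4H-chromen-4-one) | COc1ccc(-c2cc(=O)c3c(O)cc(O)cc3o2)cc1 | starting material
2 | 5,7-bis(methoxymethoxy)-2-(4-methoxyphenyl)-4H-chromen-4-one | COc1ccc(-c2cc(=O)c3c(OCOC)cc(OCOC)cc3o2)cc1 | intermediate
3 | 8-iodo-5,7-bis(methoxymethoxy)-2-(4-methoxyphenyl)-4H-chromen-4-one | COc1ccc(-c2cc(=O)c3c(OCOC)cc(OCOC)c(I)c3o2)cc1 | intermediate
4 | 2,4,6-trihydroxybenzaldehyde | O=Cc1c(O)cc(O)cc1O | starting material
5 | 2,6-dihydroxy-4-(methoxymethoxy)benzaldehyde | O=Cc1c(O)cc(OCOC)cc1O | intermediate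
6 | 1-(3-bromo-4-hydroxyphenyl)ethanone | CC(=O)c1ccc(O)c(Br)c1 | starting material
7 | 1-[3-bromo-4-(methoxymethoxy)phenyl]ethanone | CC(=O)c1ccc(OCOC)c(Br)c1 | intermediate
8 | ({1-[3-bromo-4-(methoxymethoxy)phenyl]ethenyl}oxy)trimethylsilane (silyl enol ether, not isolated) | C=C(O[Si](C)(C)C)c1ccc(OCOC)c(Br)c1 | intermediate
9 | 2-bromo-1-[3-bromo-4-(methoxymethoxy)phenyl]ethanone | O=C(CBr)c1ccc(OCOC)c(Br)c1 | intermediate
10 | rac-2-bromo-1-[3-bromo-4-(methoxymethoxy)phenyl]ethanol | OC(CBr)c1ccc(OCOC)c(Br)c1 | intermediate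
11 | rac-2-{2-bromo-1-[3-bromo-4-(methoxymethoxy)phenyl]ethoxy}-6-hydroxy-4-(methoxymethoxy)benzaldehyde | BrCC(Oc1cc(OCOC)cc(O)c1C=O)c1ccc(OCOC)c(Br)c1 | intermediate
12 | 2-({1-[3-bromo-4-(methoxymethoxy)phenyl]ethenyl}oxy)-6-hydroxy-4-(methoxymethoxy)benzaldehyde | C=C(Oc1cc(OCOC)cc(O)c1C=O)c1ccc(OCOC)c(Br)c1 | intermediate
13 | 2-hydroxy-4-(methoxymethoxy)-6-({1-[4-(methoxymethoxy)-3-(4,4,5,5-tetramethyl-1,3,2-dioxaborolan-2-yl)phenyl]ethenyl}oxy)benzaldehyde (not isolated) | C=C(Oc1cc(OCOC)cc(O)c1C=O)c1ccc(OCOC)c(B2OC(C)(C)C(C)(C)O2)c1 | intermediate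
14 | 2-hydroxy-4-(methoxymethoxy)-6-[(1-{3-[5,7-bis(methoxymethoxy)-2-(4-methoxyphenyl)-4-oxo-4H-chromen-8-yl]-4-(methoxymethoxy)phenyl}ethenyl)oxy]benzaldehyde | COc1ccc(-c2cc(=O)c3c(OCOC)cc(OCOC)c(-c4cc(C(=C)Oc5cc(OCOC)cc(O)c5C=O)ccc4OCOC)c3o2)cc1 | intermediate
15 | 8-{5-[(2S)-5-hydroxy-7-(methoxymethoxy)-4-oxo-3,4-dihydro-2H-chromen-2-yl]-2-(methoxymethoxy)phenyl}-5,7-bis(methoxymethoxy)-2-(4-methoxyphenyl)-4H-chromen-4-one | COc1ccc(-c2cc(=O)c3c(OCOC)cc(OCOC)c(-c4cc([C@@H]5CC(=O)c6c(O)cc(OCOC)cc6O5)ccc4OCOC)c3o2)cc1 | intermediate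
16 | 2,3-dihydropodocarpusflavone A (8-{5-[(2S)-5,7-dihydroxy-4-oxo-3,4-dihydro-2H-chromen-2-yl]-2-hydroxyphenyl}-5,7-dihydroxy-2-(4-methoxyphenyl)-4H-chromen-4-one) | COc1ccc(-c2cc(=O)c3c(O)cc(O)c(-c4cc([C@@H]5CC(=O)c6c(O)cc(O)cc6O5)ccc4O)c3o2)cc1 | target

**Step count and risks**

Total step count: 11. Longest linear sequence: 8 steps (steps 4 to 11, from 6).

Steps most likely to fail:

1. Step 10 (proposed new method). The acyl rhodium hydride may lose CO before the alkene inserts. Insertion may take the 5-exo course. The facial selectivity of hydride transfer may be poor. The many oxygen donors of the substrate may slow turnover. Traces of acid may hydrolyse the enol ether. The fallback uses known chemistry only, sets out from 9 and closes the same C3–C4 bond on a small fragment with the stereocenter already in place. Corey–Bakshi–Shibata reduction of 9 ((S)-2-methyl-CBS-oxazaborolidine, BH3·SMe2, THF, −20 °C) should give (1S)-2-bromo-1-[3-bromo-4-(methoxymethoxy)phenyl]ethanol F1. Mitsunobu etherification of F1 with 5 (PPh3, DIAD, toluene, 0 °C) proceeds with inversion to 2-{(1R)-2-bromo-1-[3-bromo-4-(methoxymethoxy)phenyl]ethoxy}-6-hydroxy-4-(methoxymethoxy)benzaldehyde F2. An N-heterocyclic-carbene-catalysed intramolecular acylation follows (3-benzyl-5-(2-hydroxyethyl)-4-methylthiazolium chloride as precatalyst, DBU, dioxane, 60 °C). In it the acyl-anion equivalent formed from the aldehyde displaces the primary bromide without touching C2, giving (2S)-2-[3-bromo-4-(methoxymethoxy)phenyl]-5-hydroxy-7-(methoxymethoxy)-2,3-dihydro-4H-chromen-4-one F3. One-pot Miyaura borylation to the flavanone pinacol boronate F4 and Suzuki–Miyaura coupling with 3 (KOAc, then K3PO4 at the lowest workable temperature, to limit base-induced ring opening) comes back to the route at 15.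

2. Step 9. Protodeboronation of the boronate formed in the flask, and slow transmetalation at the hindered C8 position with competing deiodination or homocoupling, may starve the cross-coupling. The fallback reverses the roles of the partners so that the aldehyde/enol ether fragment is never borylated, and sets out from 3. Miyaura borylation (PdCl2(dppf), B2pin2, KOAc, DMSO, 80 °C) gives 5,7-bis(methoxymethoxy)-2-(4-methoxyphenyl)-8-(4,4,5,5-tetramethyl-1,3,2-dioxaborolan-2-yl)-4H-chromen-4-one F5, which is isolated and purified. It is then coupled with bromide 12 under anhydrous conditions (Pd(OAc)2/SPhos, K3PO4, toluene, 90 °C), and the sequence comes back to the route at 14.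

3. Step 8. Under strong base the elimination may run the other way (loss of the aryloxide to give a bromostyrene), substitution at CH2Br may compete, or the phenoxide aldehyde may degrade. The fallback replaces the base-induced E2 by a neutral thermal syn-elimination and sets out from 11. Displacement of bromide with PhSeNa (preformed from PhSeSePh and NaBH4 in EtOH, borohydride fully consumed before addition, 0 °C) gives rac-2-hydroxy-4-(methoxymethoxy)-6-{1-[3-bromo-4-(methoxymethoxy)phenyl]-2-(phenylselanyl)ethoxy}benzaldehyde F6. Oxidation (NaIO4, NaHCO3, MeOH/THF/H2O, rt) gives the corresponding selenoxide F7, not isolated. On warming to 40–60 °C with i-Pr2NH as scavenger it eliminates toward its only β-hydrogen, and the sequence comes back to the route at 12.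

Further compounds
F1 | step 10 | (1S)-2-bromo-1-[3-bromo-4-(methoxymethoxy)phenyl]ethanol | O[C@H](CBr)c1ccc(OCOC)c(Br)c1
F2 | step 10 | 2-{(1R)-2-bromo-1-[3-bromo-4-(methoxymethoxy)phenyl]ethoxy}-6-hydroxy-4-(methoxymethoxy)benzaldehyde | BrC[C@H](Oc1cc(OCOC)cc(O)c1C=O)c1ccc(OCOC)c(Br)c1
F3 | step 10 | (2S)-2-[3-bromo-4-(methoxymethoxy)phenyl]-5-hydroxy-7-(methoxymethoxy)-2,3-dihydro-4H-chromen-4-one | O=C1C[C@@H](c2ccc(OCOC)c(Br)c2)Oc2cc(OCOC)cc(O)c12
F4 | step 10 | (2S)-5-hydroxy-7-(methoxymethoxy)-2-[4-(methoxymethoxy)-3-(4,4,5,5-tetramethyl-1,3,2-dioxaborolan-2-yl)phenyl]-2,3-dihydro-4H-chromen-4-one | O=C1C[C@@H](c2ccc(OCOC)c(B3OC(C)(C)C(C)(C)O3)c2)Oc2cc(OCOC)cc(O)c12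
F5 | step 9 | 5,7-bis(methoxymethoxy)-2-(4-methoxyphenyl)-8-(4,4,5,5-tetramethyl-1,3,2-dioxaborolan-2-yl)-4H-chromen-4-one | COc1ccc(-c2cc(=O)c3c(OCOC)cc(OCOC)c(B4OC(C)(C)C(C)(C)O4)c3o2)cc1
F6 | step 8 | rac-2-hydroxy-4-(methoxymethoxy)-6-{1-[3-bromo-4-(methoxymethoxy)phenyl]-2-(phenylselanyl)ethoxy}benzaldehyde | O=Cc1c(O)cc(OCOC)cc1OC(C[Se]c1ccccc1)c1ccc(OCOC)c(Br)c1
F7 | step 8 | rac-2-hydroxy-4-(methoxymethoxy)-6-{1-[3-bromo-4-(methoxymethoxy)phenyl]-2-(phenylseleninyl)ethoxy}benzaldehyde | O=Cc1c(O)cc(OCOC)cc1OC(C[Se](=O)c1ccccc1)c1ccc(OCOC)c(Br)c1
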